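**Plan**
- Retrosynthesis: the diphenylmethylene ketal on the ring B catechol and the 3-O-benzoate come off first; ring C is then cut at O1–C2 and C4–C4a, giving 2,4-diprenylphloroglucinol and an α-benzoyloxy aroylacetate. The keto ester is cut at C2–C3 (Claisen) and at C3–O (benzoyloxylation), the phenol at its two aryl–prenyl bonds.
- Forward: ring A is prepared first by double C-prenylation of a carboxylate-blocked phloroglucinol and decarboxylation; the ring B keto ester is built in three steps; ring C closes in one thermal condensation; two deprotections finish.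
- Enabling feature: ring A has prenyl groups at C6 and C8 and hydroxyls at C5 and C7, so in the phloroglucinol precursor the only unsubstituted carbon (future C4a) lies between two equivalent hydroxyl-bearing carbons (future C5 and C8a). Acylation and ring closure can therefore give only one chromone.
- Stereochemistry: the target has no stereocentre and its prenyl double bonds carry two identical methyl groups, so nothing has to be controlled. The one stereocentre met on the way (α-carbon of the keto ester, racemic) becomes sp2 C3.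

Key step: step 6

Remark: ethyl 3,4-dihydroxybenzoate (commercial) is used in place of the methyl ester so that the Claisen step involves only ethoxide and gives a single ester.

**Step 1**
Reactants: 1 methyl 2,4,6-trihydroxybenzoate; 2 prenyl bromide (1-bromo-3-methylbut-2-ene)
Product: 4 methyl 2,4,6-trihydroxy-3,5-bis(3-methylbut-2-enyl)benzoate, via monoprenyl ester 3 (not isolated)
Conditions: 2 (2.1 equiv), 10% aq KOH, 0 °C, Ar; then cold 1 M HCl
Reagents that add atoms: none
Why: In cold aqueous alkali the phenoxide of the ester is alkylated at its two free ring carbons (C-alkylation of an ambident phenolate, favoured by the protic medium, as in the diprenylation of acylphloroglucinols), while the ester blocks the third ring carbon.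

**Step 2**
Reactants: 4 methyl 2,4,6-trihydroxy-3,5-bis(3-methylbut-2-enyl)benzoate
Product: 6 2,4-bis(3-methylbut-2-enyl)benzene-1,3,5-triol, via diprenylphloroglucinolcarboxylic acid 5 (not isolated)
Conditions: KOH, MeOH–H2O (degassed), reflux, Ar; then 1 M HCl to pH 3–4, 0 → 40 °C; product kept under Ar
Reagents that add atoms: none
Why: Saponification followed by protodecarboxylation, which is facile for 2,4,6-trihydroxybenzoic acids through ipso-protonation of the electron-rich ring, and the dilute acid near room temperature should be too weak to cyclise the prenyl groups.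

**Step 3**
Reactants: 7 ethyl 3,4-dihydroxybenzoate; 8 dichlorodiphenylmethane
Product: 9 ethyl 2,2-diphenyl-1,3-benzodioxole-5-carboxylate
Conditions: 8 (1.5 equiv), neat, 170–180 °C, Ar stream
Reagents that add atoms: none
Why: Thermal double substitution of the geminal dichloride by the catechol gives the diphenylmethylene ketal, a standard catechol protection that withstands base and heat.

**Step 4**
Reactants: 9 ethyl 2,2-diphenyl-1,3-benzodioxole-5-carboxylate
Product: 10 ethyl 3-(2,2-diphenyl-1,3-benzodioxol-5-yl)-3-oxopropanoate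
Conditions: EtOAc (1.5 equiv), LiN(SiMe3)2 (2.5 equiv), THF, −78 → 0 °C; AcOH quench
Reagents that add atoms: ethyl acetate, CCOC(C)=O
Why: Crossed Claisen condensation in which the lithium enolate of ethyl acetate adds to the non-enolisable aryl ester and the second equivalent of base drives the reaction by deprotonating the β-keto ester.

**Step 5**
Reactants: 10 ethyl 3-(2,2-diphenyl-1,3-benzodioxol-5-yl)-3-oxopropanoate
Product: 11 ethyl 2-(benzoyloxy)-3-(2,2-diphenyl-1,3-benzodioxol-5-yl)-3-oxopropanoate (racemic)
Conditions: NaH (1.05 equiv), THF, 0 °C; then (PhCO2)2 (1.0 equiv), 0 °C → rt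
Reagents that add atoms: dibenzoyl peroxide, O=C(OOC(=O)c1ccccc1)c1ccccc1
Why: The sodium enolate attacks the O–O bond of the peroxide (electrophilic α-benzoyloxylation of a 1,3-dicarbonyl compound), giving the α-acyloxy keto ester as a racemate whose stereocentre is lost later.

**Step 6**
Reactants: 6 2,4-bis(3-methylbut-2-enyl)benzene-1,3,5-triol; 11 ethyl 2-(benzoyloxy)-3-(2,2-diphenyl-1,3-benzodioxol-5-yl)-3-oxopropanoate
Product: 14 3-(benzoyloxy)-2-(2,2-diphenyl-1,3-benzodioxol-5-yl)-5,7-dihydroxy-6,8-bis(3-methylbut-2-enyl)chromen-4-one, via aroyl(benzoyloxy)ketene 12 (not isolated), via C-acylphloroglucinol diketone 13 (not isolated)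
Conditions: neat melt of 6 and 11 (1.5 equiv), no catalyst, microwave, 230–240 °C, 3–5 min, Ar, open vessel (EtOH and H2O distil off)
Reagents that add atoms: none
Why: On flash heating without catalyst the β-keto ester 11 loses ethanol to the acylketene 12, which is captured by the single unsubstituted ring carbon of phenol 6 to form the C4–C4a bond in diketone 13 (an aryl ester formed at oxygen can revert to the ketene at this temperature, whereas C-acylation is irreversible). One of the two equivalent hydroxyls flanking the new ketone then adds to the aroyl carbonyl in a 6-exo-trig closure and loss of water forms O1–C2, giving ring C as an aromatic 4-pyranone. The closest known reaction is the catalyst-free thermal condensation of phloroglucinol with aroylacetates (Mentzer pyrone synthesis, a Simonis-type chromone annulation), which also accepts α-substituted keto esters. No stereocentre is created; the racemic α-carbon of 11 ends as sp2 C3. The step needs chromone and not coumarin formation, a single regiochemistry and intact prenyl groups: the absence of acid and the high carbon nucleophilicity of the trihydroxybenzene favour acylation at carbon over Pechmann-type closure, the substrate offers only one free carbon between two equivalent hydroxyls, and the short acid-free heating should spare the ortho-prenylphenol units from cyclising to chromans. A benzoyl shift between hydroxyls would be without consequence because step 7 cleaves every benzoate.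

**Step 7**
Reactants: 14 3-(benzoyloxy)-2-(2,2-diphenyl-1,3-benzodioxol-5-yl)-5,7-dihydroxy-6,8-bis(3-methylbut-2-enyl)chromen-4-one
Product: 15 2-(2,2-diphenyl-1,3-benzodioxol-5-yl)-3,5,7-trihydroxy-6,8-bis(3-methylbut-2-enyl)chromen-4-one
Conditions: K2CO3 (2 equiv), MeOH–THF, 0 °C → rt, Ar; AcOH quench
Reagents that add atoms: none
Why: Base-mediated methanolysis (transesterification) of the enol-type 3-O-benzoate is fast, whereas the ketal, the prenyl groups and the chromone are inert to carbonate, and argon keeps the flavonol anion from autoxidation.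

**Step 8**
Reactants: 15 2-(2,2-diphenyl-1,3-benzodioxol-5-yl)-3,5,7-trihydroxy-6,8-bis(3-methylbut-2-enyl)chromen-4-one
Product: 16 2-(3,4-dihydroxyphenyl)-3,5,7-trihydroxy-6,8-bis(3-methylbut-2-enyl)chromen-4-one (target)
Conditions: AcOH–H2O 4:1, 90 °C, Ar
Reagents that add atoms: none
Why: Acid-catalysed ketal hydrolysis through the stabilised diaryl oxocarbenium ion releases the catechol and benzophenone, and acetic acid is expected to be too weak to protonate the prenyl double bonds at a competitive rate.

**Compound list**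
1 | methyl 2,4,6-trihydroxybenzoate | COC(=O)c1c(O)cc(O)cc1O | starting material
2 | prenyl bromide (1-bromo-3-methylbut-2-ene) | CC(C)=CCBr | starting material
3 | methyl 2,4,6-trihydroxy-3-(3-methylbut-2-enyl)benzoate (not isolated) | COC(=O)c1c(O)cc(O)c(CC=C(C)C)c1O | intermediate
4 | methyl 2,4,6-trihydroxy-3,5-bis(3-methylbut-2-enyl)benzoate | COC(=O)c1c(O)c(CC=C(C)C)c(O)c(CC=C(C)C)c1O | intermediate
5 | 2,4,6-trihydroxy-3,5-bis(3-methylbut-2-enyl)benzoic acid (not isolated) | OC(=O)c1c(O)c(CC=C(C)C)c(O)c(CC=C(C)C)c1O | intermediate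
6 | 2,4-bis(3-methylbut-2-enyl)benzene-1,3,5-triol | CC(C)=CCc1c(O)cc(O)c(CC=C(C)C)c1O | intermediate
7 | ethyl 3,4-dihydroxybenzoate | CCOC(=O)c1ccc(O)c(O)c1 | starting material
8 | dichlorodiphenylmethane | ClC(Cl)(c1ccccc1)c1ccccc1 | starting material
9 | ethyl 2,2-diphenyl-1,3-benzodioxole-5-carboxylate | CCOC(=O)c1ccc2OC(c3ccccc3)(c3ccccc3)Oc2c1 | intermediate
10 | ethyl 3-(2,2-diphenyl-1,3-benzodioxol-5-yl)-3-oxopropanoate | CCOC(=O)CC(=O)c1ccc2OC(c3ccccc3)(c3ccccc3)Oc2c1 | intermediate
11 | ethyl 2-(benzoyloxy)-3-(2,2-diphenyl-1,3-benzodioxol-5-yl)-3-oxopropanoate (racemic) | CCOC(=O)C(OC(=O)c1ccccc1)C(=O)c1ccc2OC(c3ccccc3)(c3ccccc3)Oc2c1 | intermediate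
12 | 1-(2,2-diphenyl-1,3-benzodioxol-5-yl)-1,3-dioxoprop-2-en-2-yl benzoate, the aroyl(benzoyloxy)ketene (not isolated) | O=C=C(OC(=O)c1ccccc1)C(=O)c1ccc2OC(c3ccccc3)(c3ccccc3)Oc2c1 | intermediate
13 | 1-(2,2-diphenyl-1,3-benzodioxol-5-yl)-1,3-dioxo-3-[2,4,6-trihydroxy-3,5-bis(3-methylbut-2-enyl)phenyl]propan-2-yl benzoate (racemic, not isolated) | CC(C)=CCc1c(O)c(CC=C(C)C)c(O)c(C(=O)C(OC(=O)c2ccccc2)C(=O)c2ccc3OC(c4ccccc4)(c4ccccc4)Oc3c2)c1O | intermediate
14 | 3-(benzoyloxy)-2-(2,2-diphenyl-1,3-benzodioxol-5-yl)-5,7-dihydroxy-6,8-bis(3-methylbut-2-enyl)chromen-4-one | CC(C)=CCc1c(O)c(CC=C(C)C)c2oc(-c3ccc4OC(c5ccccc5)(c5ccccc5)Oc4c3)c(OC(=O)c3ccccc3)c(=O)c2c1O | intermediate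
15 | 2-(2,2-diphenyl-1,3-benzodioxol-5-yl)-3,5,7-trihydroxy-6,8-bis(3-methylbut-2-enyl)chromen-4-one | CC(C)=CCc1c(O)c(CC=C(C)C)c2oc(-c3ccc4OC(c5ccccc5)(c5ccccc5)Oc4c3)c(O)c(=O)c2c1O | intermediate
16 | 2-(3,4-dihydroxyphenyl)-3,5,7-trihydroxy-6,8-bis(3-methylbut-2-enyl)chromen-4-one | CC(C)=CCc1c(O)c(CC=C(C)C)c2oc(-c3ccc(O)c(O)c3)c(O)c(=O)c2c1O | target

**Totals**
Total step count: 8.
Longest linear sequence: 6 steps (steps 3, 4, 5, 6, 7, 8).

**Steps most likely to fail**

1. Step 6. At the temperature needed to generate the ketene, the ortho-prenylphenol units may add a hydroxyl across the neighbouring double bond, the keto ester may fragment before it acylates carbon, and acylation at oxygen followed by closure onto carbon would lead into the coumarin series. Fallback (sets out from 2, returns to the route at 16): the acyl carbon is placed on ring A before ring C is built, and the ring is closed oxidatively under base.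
   - Prenyl bromide 2 and commercial 2,4,6-trihydroxyacetophenone in cold 10% aq KOH should give 1-[2,4,6-trihydroxy-3,5-bis(3-methylbut-2-enyl)phenyl]ethanone F1.
   - MOMCl and i-Pr2NEt in CH2Cl2 protect the para and one ortho hydroxyl, leaving the hydrogen-bonded one free, to give 1-[2-hydroxy-4,6-bis(methoxymethoxy)-3,5-bis(3-methylbut-2-enyl)phenyl]ethanone F2.
   - Claisen–Schmidt condensation with commercial 3,4-bis(methoxymethoxy)benzaldehyde (KOH, EtOH–H2O, rt) gives (E)-3-[3,4-bis(methoxymethoxy)phenyl]-1-[2-hydroxy-4,6-bis(methoxymethoxy)-3,5-bis(3-methylbut-2-enyl)phenyl]prop-2-en-1-one F3.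
   - Algar–Flynn–Oyamada oxidation (H2O2, NaOH, MeOH, 0 °C) attacks only the electron-poor enone and closes the ring to 2-[3,4-bis(methoxymethoxy)phenyl]-3-hydroxy-5,7-bis(methoxymethoxy)-6,8-bis(3-methylbut-2-enyl)chromen-4-one F4.
   - Methanolic HCl at mild temperature removes the four MOM groups and gives 16.

2. Step 1. The phenoxide may be alkylated at oxygen, or a third time at an already substituted carbon with loss of aromaticity, or the reaction may stall at the mono stage, so that the wanted 3,5-dialkylation is only one of several competing pathways. Fallback (sets out from 2, returns at 6): the prenyl groups are introduced one at a time by directed ortho-metalation.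
   - Commercial phloroglucinol with MOMCl and i-Pr2NEt gives 1,3,5-tris(methoxymethoxy)benzene F5.
   - Lithiation between two MOM ethers (n-BuLi, THF, 0 °C), then CuBr·SMe2 and 2, gives 1,3,5-tris(methoxymethoxy)-2-(3-methylbut-2-enyl)benzene F6.
   - A second cycle of the same operations gives 1,3,5-tris(methoxymethoxy)-2,4-bis(3-methylbut-2-enyl)benzene F7.
   - Methanolic HCl at room temperature releases 6.

3. Step 8. During ketal hydrolysis the C5 or C7 hydroxyl may add under acid catalysis to a neighbouring prenyl double bond, and the liberated catechol may oxidise in air. Fallback (sets out from 7, returns at 16): the catechol is carried as silyl ethers so that no acidic deprotection is needed.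
   - Ester 7 with TBSCl and imidazole in DMF gives ethyl 3,4-bis(tert-butyldimethylsilyloxy)benzoate F8.
   - The Claisen condensation of step 4 converts it into ethyl 3-[3,4-bis(tert-butyldimethylsilyloxy)phenyl]-3-oxopropanoate F9.
   - The benzoyloxylation of step 5 gives ethyl 2-(benzoyloxy)-3-[3,4-bis(tert-butyldimethylsilyloxy)phenyl]-3-oxopropanoate F10 (racemic).
   - Thermal condensation with 6 as in step 6 should give 3-(benzoyloxy)-2-[3,4-bis(tert-butyldimethylsilyloxy)phenyl]-5,7-dihydroxy-6,8-bis(3-methylbut-2-enyl)chromen-4-one F11.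
   - K2CO3 in MeOH, then TBAF buffered with AcOH in THF at 0 °C under Ar, would give 16.

**Further compounds**
F1 | step 6 | 1-[2,4,6-trihydroxy-3,5-bis(3-methylbut-2-enyl)phenyl]ethanone | CC(=O)c1c(O)c(CC=C(C)C)c(O)c(CC=C(C)C)c1O
F2 | step 6 | 1-[2-hydroxy-4,6-bis(methoxymethoxy)-3,5-bis(3-methylbut-2-enyl)phenyl]ethanone | CC(=O)c1c(O)c(CC=C(C)C)c(OCOC)c(CC=C(C)C)c1OCOC
F3 | step 6 | (E)-3-[3,4-bis(methoxymethoxy)phenyl]-1-[2-hydroxy-4,6-bis(methoxymethoxy)-3,5-bis(3-methylbut-2-enyl)phenyl]prop-2-en-1-one | COCOc1ccc(/C=C/C(=O)c2c(O)c(CC=C(C)C)c(OCOC)c(CC=C(C)C)c2OCOC)cc1OCOC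
F4 | step 6 | 2-[3,4-bis(methoxymethoxy)phenyl]-3-hydroxy-5,7-bis(methoxymethoxy)-6,8-bis(3-methylbut-2-enyl)chromen-4-one | COCOc1ccc(-c2oc3c(CC=C(C)C)c(OCOC)c(CC=C(C)C)c(OCOC)c3c(=O)c2O)cc1OCOC
F5 | step 1 | 1,3,5-tris(methoxymethoxy)benzene | COCOc1cc(OCOC)cc(OCOC)c1
F6 | step 1 | 1,3,5-tris(methoxymethoxy)-2-(3-methylbut-2-enyl)benzene | COCOc1cc(OCOC)c(CC=C(C)C)c(OCOC)c1
F7 | step 1 | 1,3,5-tris(methoxymethoxy)-2,4-bis(3-methylbut-2-enyl)benzene | COCOc1cc(OCOC)c(CC=C(C)C)c(OCOC)c1CC=C(C)C
F8 | step 8 | ethyl 3,4-bis(tert-butyldimethylsilyloxy)benzoate | CCOC(=O)c1ccc(O[Si](C)(C)C(C)(C)C)c(O[Si](C)(C)C(C)(C)C)c1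
F9 | step 8 | ethyl 3-[3,4-bis(tert-butyldimethylsilyloxy)phenyl]-3-oxopropanoate | CCOC(=O)CC(=O)c1ccc(O[Si](C)(C)C(C)(C)C)c(O[Si](C)(C)C(C)(C)C)c1
F10 | step 8 | ethyl 2-(benzoyloxy)-3-[3,4-bis(tert-butyldimethylsilyloxy)phenyl]-3-oxopropanoate (racemic) | CCOC(=O)C(OC(=O)c1ccccc1)C(=O)c1ccc(O[Si](C)(C)C(C)(C)C)c(O[Si](C)(C)C(C)(C)C)c1
F11 | step 8 | 3-(benzoyloxy)-2-[3,4-bis(tert-butyldimethylsilyloxy)phenyl]-5,7-dihydroxy-6,8-bis(3-methylbut-2-enyl)chromen-4-one | CC(C)=CCc1c(O)c(CC=C(C)C)c2oc(-c3ccc(O[Si](C)(C)C(C)(C)C)c(O[Si](C)(C)C(C)(C)C)c3)c(OC(=O)c3ccccc3)c(=O)c2c1O
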